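## Analysis of the target

The target 16 is an ether of two 2-(2-phenylethyl)chromone units. The aromatic unit (ring A = benzo ring, ring B = pyranone, primed locants) carries OMe at C7' and the ether oxygen at C6'. The other unit is a 5,6,7,8-tetrahydrochromone (ring C = C4a, C5 to C8, C8a; ring D = pyranone) bound through O8. Ring C holds four contiguous oxygenated stereocentres, (5S,6R,7S,8S): O7 and O8 are cis, O6 is trans to O7, and O5 is trans to O6, so O5, O7 and O8 lie on one face (α below) and O6 on the other (β). Every C–O bond of ring C is allylic or homoallylic to C4a=C8a, so acid (ionisation at C5, helped by O1) or base (H8 is a vinylogous α-proton of the C4 carbonyl) can start eliminations that end in a flat chromone; the pyranones also open with hard nucleophiles. The synthesis is hard for two reasons: four oxygens must be placed with defined relative and absolute configuration on a ring that is only dehydrations away from an arene, and O8 rather than O7 must be joined to an electron-rich aryl carbon without disturbing C8. The strategy rests on one feature: ring C is a reduced chromone benzo ring, and its cis pair O7/O8 sits on C7–C8, the bond next to the ring fusion, where a dioxygenase places a cis-diol on a fused arene. One O2 across C7–C8 of the flat chromone 4 gives both centres and leaves C5=C6 as the handle for the trans pair O5/O6; both halves share one skeleton, so the ester 2 serves twice.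

## Retrosynthetic reasoning

16 to 15. The last operation is the removal of two silyl ethers from O5 and O6. These groups are needed because the aryl ether must be formed on a substrate in which only O7 and O8 are free, and fluoride under buffered conditions spares the acid- and base-sensitive ring C.

15 to 10 and 14. The C6'–O8 bond is cut on the aryl side. Arylation of the O8 alkoxide neither makes nor breaks a bond at C8, so the configuration set earlier is carried through. Cutting on the alkyl side would require an SN2 displacement at C8 with inversion, hence a 7,8-trans precursor that the chosen dearomatisation cannot deliver. The cut is convergent: 10 holds all four stereocentres and 14 is a plain aromatic chromone. The forward reaction must select O8 over O7 in the diol 10.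

14 to 13, 12, 11 and 2. The iodide 14 comes from the bromide 13 by halide exchange, because secondary alcohols couple reliably under copper catalysis only with aryl iodides. 13 is disconnected at O1'–C2' and C3'–C4' in the standard way, to the diketone 12 and then to the acetophenone 11 and the ester 2.

10 to 9 to 8. The free 7,8-diol of 10 is traced to the isopropylidene acetal 9 and the silyl ethers of 9 to the 5,6-diol 8. This exchange of protecting groups is what tells the O5/O6 pair from the O7/O8 pair: the cis pair is tied up as a cyclic acetal from the moment it is made, so the trans pair can be capped separately.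

8 to 7 to 6. The C5–O bond is cut back to the β-epoxide 7 and the epoxide to the alkene 6. The trans relation of O5 and O6 follows from anti opening of the epoxide. The opening occurs at C5 because positive charge there is shared with O1 through C4a=C8a, whereas C6 is deactivated by the adjacent C7–O bond. The β face is chosen by the cis-fused acetal of 6, which covers the α face.

6 to 5 to 4. The acetal 6 comes from the cis-diol 5, and in 5 both C–O bonds at C7 and C8 are cut at once, which leads back to the aromatic chromone 4. This is the disconnection that carries the strategy: two stereocentres and the loss of aromaticity are obtained in one enzymatic event, and nothing but a flat, easily made arene has to be prepared beforehand.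

4 to 3 to 1 and 2. The chromone 4 is opened to the diketone 3, which comes from the acetophenone 1 and the ester 2 by a Claisen condensation. Two reliable steps reach the key precursor, so the risk of the route sits in the dearomatisation.

## Alternatives that were turned down

Alternative 1: The ether is kept and rings A and B are taken apart, at C4a'–C5' and O1'–C2', into an open poly-β-carbonyl chain. The chain ends in a dimethyl acetal and already carries the O8 oxygen on the carbon that becomes C6'. In the forward direction BF3·OEt2 ionises the acetal, the methylene that becomes C4a' attacks the oxocarbenium ion, loss of methanol and tautomerisation give the phenol of ring A, and this phenol condenses with the C2' ketone to close ring B. The product is the tris-silyl ether A1, one deprotection from 16.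
- For: the ether oxygen is attached before ring A exists, so the O7/O8 question is settled by ordinary protection of a triol and not by a selective arylation. On this point, and on the one-step endgame, it is stronger than the chosen route.
- Against: it does nothing for the four stereocentres of ring C, which must still come from elsewhere. The masked polyketone is hard to assemble and can cyclise in other modes (O- against C-attack, other aldol partners). BF3·OEt2 meets three silyl ethers on a ring that aromatises by ionisation at C5.
- Comparison: the chosen route takes both chromone rings from a two-step textbook sequence and spends its one risky step on ring C.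

Alternative 2: Only ring A is disconnected, by a ketene–alkyne benzannulation. A diazo ketone that carries the ring C/D alkoxy group is irradiated above 300 nm. Wolff rearrangement gives a vinylketene, [2+2] addition of the ynol ether A3, four-electron opening of the cyclobutenone and six-electron closure give the phenol A2.
- For: the substitution pattern of ring A is fixed by the mechanism, and the conditions are neutral and metal-free, so C8 sees no base. On this point it is as good as or better than a copper-mediated coupling.
- Against: A2 is still far from 16. O-Methylation, ortho-acylation and the whole construction of ring B (strong base, then acid) must be carried out on the fully functionalised ring C. The diazo ketone has to be built on the precious fragment. Ring D absorbs near 300 nm and competes for the light. The stereocentres are again left to another method.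
- Comparison: the chosen route brings the aromatic half in as the finished chromone 14 and has fewer operations after the two halves are joined.

Alternative 3: Ring D is disconnected at O1–C8a from a ring C taken from shikimic acid A5, whose carboxyl carbon becomes C4. A 1,3-diketone built on that carbon adds through its enol oxygen to the enone β-carbon (6-endo-trig), and Pd(OCOCF3)2 under O2 dehydrogenates the adduct to the pyranone A4.
- For: C6, C7 and C8 come from the chiral pool with the correct absolute configuration, and O8 is the allylic hydroxyl of A5 and so chemically distinct from O7. On certainty of configuration and supply this alternative is stronger than the chosen route, which depends on an enzyme screen.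
- Against: C5 arrives as a CH2 group, so the fourth stereocentre needs a late, face-selective C–H oxidation beside two benzylic CH2 groups. The oxidative palladium step acts on a ring that becomes an arene by further dehydrogenation or by loss of silanol. The linear sequence is long.
- Comparison: the chosen route installs all four oxygens by two face-selective additions to C=C bonds, with O5 arriving together with its configuration, at the price of one unprecedented biotransformation.

Key step: step 3

Remarks on the chemistry: the α face of ring C is the face that carries O7 and O8. In step 3 the hydrogen atoms come from NADH, which the cells regenerate from glucose, so glucose is treated as the terminal reductant. It is assumed that a strain with a naphthalene-type dioxygenase that accepts 4 can be found by screening.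

## Route

Step 1
Reactants: 1 1-(2-hydroxyphenyl)ethanone; 2 methyl 3-phenylpropanoate
Product: 3 1-(2-hydroxyphenyl)-5-phenylpentane-1,3-dione
Conditions: NaH (4 equiv), THF, 65 °C; then 1 M aq. HCl
Reagents that add atoms: none
Why: Crossed Claisen condensation: the dianion of 1 (phenoxide and methyl ketone enolate) attacks the ester carbonyl of 2, and formation of the stable diketone enolate drives the equilibrium; no stereocentre is formed.

Step 2
Reactants: 3 1-(2-hydroxyphenyl)-5-phenylpentane-1,3-dione
Product: 4 2-(2-phenylethyl)-4H-chromen-4-one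
Conditions: H2SO4 (cat.), AcOH, 100 °C
Reagents that add atoms: none
Why: Acid-catalysed cyclodehydration: the phenol adds to the distal ketone and water is lost to give the aromatic 4-pyranone, the standard chromone closure.

Step 3
Reactants: 4 2-(2-phenylethyl)-4H-chromen-4-one
Product: 5 (7S,8S)-7,8-dihydroxy-2-(2-phenylethyl)-7,8-dihydro-4H-chromen-4-one
Conditions: resting whole cells of E. coli expressing naphthalene 1,2-dioxygenase (genes of Pseudomonas sp. NCIB 9816-4, no cis-diol dehydrogenase), glucose, phosphate buffer pH 7.2, air, 30 °C; 4 fed in DMSO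
Reagents that add atoms: dioxygen, O=O
Why: Proposed new method: the reduced Rieske [2Fe-2S] cluster passes two electrons from NADH to the mononuclear non-haem iron centre, which binds O2 and transfers both oxygen atoms to the same face of C7 and C8 of 4, so the cis relation is mechanistic and ring C loses its aromaticity in one turnover. The closest known reaction type is the cis-dihydroxylation of naphthalene to its (1R,2S)-diol and of benzo-fused heteroarenes such as quinoline in the carbocyclic ring by this enzyme class; a chromone has not been shown to react in this way, which is why the step counts as new. No ring is closed. Both new stereocentres, C7 and C8, are controlled by the enzyme pocket alone: if ring D lies where the distal ring of naphthalene lies, oxygen arrives on the same face as in naphthalene, and this is (7S,8S) here because O1 on C8a changes the CIP order at C8 only. The step needs site selectivity for C7–C8 over C5–C6, over the phenyl ring and over benzylic hydroxylation of the chain, and it needs one face. The preference of the enzyme for the bond next to the ring fusion of a fused bicyclic arene, the peri carbonyl that encumbers C5–C6, and the distance of the phenylethyl arm from iron when ring C is bound are expected to supply this. The host has no diol dehydrogenase, so the diol is not re-aromatised, and wild-type and active-site variants would be screened to secure activity and configuration.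

Step 4
Reactants: 5 (7S,8S)-7,8-dihydroxy-2-(2-phenylethyl)-7,8-dihydro-4H-chromen-4-one
Product: 6 (7S,8S)-7,8-(isopropylidenedioxy)-2-(2-phenylethyl)-7,8-dihydro-4H-chromen-4-one
Conditions: 2,2-dimethoxypropane, PPTS (cat.), acetone, 0 °C to rt
Reagents that add atoms: 2,2-dimethoxypropane, COC(C)(C)OC
Why: Acid-catalysed transacetalisation closes a cis-fused 1,3-dioxolane on the cis-diol; the weak acid and low temperature keep the dihydrodiol from dehydrating to a phenol, and no stereocentre changes.

Step 5
Reactants: 6 (7S,8S)-7,8-(isopropylidenedioxy)-2-(2-phenylethyl)-7,8-dihydro-4H-chromen-4-one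
Product: 7 (5R,6R,7S,8S)-5,6-epoxy-7,8-(isopropylidenedioxy)-2-(2-phenylethyl)-5,6,7,8-tetrahydro-4H-chromen-4-one
Conditions: mCPBA, NaHCO3, CH2Cl2, 0 °C to rt
Reagents that add atoms: 3-chloroperbenzoic acid, OOC(=O)c1cccc(Cl)c1
Why: Prilezhaev epoxidation of C5=C6, the only double bond that is not part of a push-pull pyranone; the peracid approaches the β face because the cis-fused dioxolane covers the α face, which sets C6 (and provisionally C5), and the buffer keeps the epoxide from opening.

Step 6
Reactants: 7 (5R,6R,7S,8S)-5,6-epoxy-7,8-(isopropylidenedioxy)-2-(2-phenylethyl)-5,6,7,8-tetrahydro-4H-chromen-4-one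
Product: 8 (5S,6R,7S,8S)-5,6-dihydroxy-7,8-(isopropylidenedioxy)-2-(2-phenylethyl)-5,6,7,8-tetrahydro-4H-chromen-4-one
Conditions: HClO4 (cat.), THF/H2O (3:1), 0 °C
Reagents that add atoms: water, O
Why: Acid-catalysed epoxide hydrolysis of borderline SN2 character: the C5–O bond breaks because charge at C5 is shared with O1 through C4a=C8a while C6 is deactivated by the C7–O bond, and water enters C5 from the α face, anti to the leaving oxygen, so C5 is inverted to S and the 5,6-diol is trans. The dilute acid at 0 °C should leave the cis-fused dioxolane intact.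

Step 7
Reactants: 8 (5S,6R,7S,8S)-5,6-dihydroxy-7,8-(isopropylidenedioxy)-2-(2-phenylethyl)-5,6,7,8-tetrahydro-4H-chromen-4-one
Product: 9 (5S,6S,7R,8S)-5,6-bis[(tert-butyldimethylsilyl)oxy]-7,8-(isopropylidenedioxy)-2-(2-phenylethyl)-5,6,7,8-tetrahydro-4H-chromen-4-one
Conditions: TBSOTf, 2,6-lutidine, CH2Cl2, −20 °C to rt
Reagents that add atoms: tert-butyldimethylsilyl trifluoromethanesulfonate, CC(C)(C)[Si](C)(C)OS(=O)(=O)C(F)(F)F
Why: Silylation with the silyl triflate, which is reactive enough for O5 (hindered and hydrogen-bonded to the C4 carbonyl); the weak hindered base does not touch H8, and the configuration is unchanged (the descriptors at C6 and C7 change only through CIP priorities).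

Step 8
Reactants: 9 (5S,6S,7R,8S)-5,6-bis[(tert-butyldimethylsilyl)oxy]-7,8-(isopropylidenedioxy)-2-(2-phenylethyl)-5,6,7,8-tetrahydro-4H-chromen-4-one
Product: 10 (5S,6S,7R,8S)-5,6-bis[(tert-butyldimethylsilyl)oxy]-7,8-dihydroxy-2-(2-phenylethyl)-5,6,7,8-tetrahydro-4H-chromen-4-one
Conditions: AcOH/H2O/THF (4:1:1), 45 °C
Reagents that add atoms: none
Why: Acid hydrolysis of the isopropylidene acetal; hindered secondary tert-butyldimethylsilyl ethers are cleaved much more slowly by aqueous acetic acid, so only O7 and O8 are set free.

Step 9
Reactants: 11 1-(5-bromo-2-hydroxy-4-methoxyphenyl)ethanone; 2 methyl 3-phenylpropanoate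
Product: 12 1-(5-bromo-2-hydroxy-4-methoxyphenyl)-5-phenylpentane-1,3-dione
Conditions: NaH (4 equiv), THF, 65 °C; then 1 M aq. HCl
Reagents that add atoms: none
Why: Crossed Claisen condensation as in step 1; the aryl bromide and the methyl ether are inert to NaH.

Step 10
Reactants: 12 1-(5-bromo-2-hydroxy-4-methoxyphenyl)-5-phenylpentane-1,3-dione
Product: 13 6-bromo-7-methoxy-2-(2-phenylethyl)-4H-chromen-4-one
Conditions: H2SO4 (cat.), AcOH, 100 °C
Reagents that add atoms: none
Why: Acid-catalysed cyclodehydration to the chromone as in step 2; the bromine ends at C6' and the methoxy group at C7'.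

Step 11
Reactants: 13 6-bromo-7-methoxy-2-(2-phenylethyl)-4H-chromen-4-one
Product: 14 6-iodo-7-methoxy-2-(2-phenylethyl)-4H-chromen-4-one
Conditions: CuI (5 mol%), trans-N,N'-dimethylcyclohexane-1,2-diamine (10 mol%), NaI (2 equiv), 1,4-dioxane, 110 °C
Reagents that add atoms: sodium iodide, [Na+].[I-]
Why: Copper-catalysed aromatic Finkelstein reaction, driven by the excess of NaI and the low solubility of NaBr in dioxane; the iodide is made because copper-catalysed etherification of a secondary alcohol is reliable only with aryl iodides.

Step 12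
Reactants: 10 (5S,6S,7R,8S)-5,6-bis[(tert-butyldimethylsilyl)oxy]-7,8-dihydroxy-2-(2-phenylethyl)-5,6,7,8-tetrahydro-4H-chromen-4-one; 14 6-iodo-7-methoxy-2-(2-phenylethyl)-4H-chromen-4-one
Product: 15 6-{[(5S,6S,7R,8S)-5,6-bis[(tert-butyldimethylsilyl)oxy]-7-hydroxy-4-oxo-2-(2-phenylethyl)-5,6,7,8-tetrahydro-4H-chromen-8-yl]oxy}-7-methoxy-2-(2-phenylethyl)-4H-chromen-4-one
Conditions: CuI (20 mol%), 3,4,7,8-tetramethyl-1,10-phenanthroline (40 mol%), Cs2CO3, 4 Å molecular sieves, toluene, 85 °C; 14 in excess
Reagents that add atoms: none
Why: Ullmann-type copper-catalysed C–O coupling of an aryl iodide with a secondary alcohol; C8 keeps its configuration because no bond to it is made or broken. O8–H is the more acidic hydroxyl (its carbon is attached to the electron-poor C8a) and the less hindered one (O7 is flanked by the C6 silyl ether), so the copper alkoxide should form and couple at O8.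

Step 13
Reactants: 15 6-{[(5S,6S,7R,8S)-5,6-bis[(tert-butyldimethylsilyl)oxy]-7-hydroxy-4-oxo-2-(2-phenylethyl)-5,6,7,8-tetrahydro-4H-chromen-8-yl]oxy}-7-methoxy-2-(2-phenylethyl)-4H-chromen-4-one
Product: 16 6-{[(5S,6R,7S,8S)-5,6,7-trihydroxy-4-oxo-2-(2-phenylethyl)-5,6,7,8-tetrahydro-4H-chromen-8-yl]oxy}-7-methoxy-2-(2-phenylethyl)-4H-chromen-4-one
Conditions: HF·pyridine, pyridine, THF, 0 °C to rt
Reagents that add atoms: none
Why: Fluoride cleavage of both silyl ethers under buffered, weakly acidic conditions, which avoids base at the vinylogous α-position C8 and strong acid at C5; no stereocentre is touched.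

## Compound list

1 | 1-(2-hydroxyphenyl)ethanone | CC(=O)c1ccccc1O | starting material
2 | methyl 3-phenylpropanoate | COC(=O)CCc1ccccc1 | starting material
3 | 1-(2-hydroxyphenyl)-5-phenylpentane-1,3-dione | O=C(CC(=O)CCc1ccccc1)c1ccccc1O | intermediate
4 | 2-(2-phenylethyl)-4H-chromen-4-one | O=c1cc(CCc2ccccc2)oc2ccccc12 | intermediate
5 | (7S,8S)-7,8-dihydroxy-2-(2-phenylethyl)-7,8-dihydro-4H-chromen-4-one | O[C@@H]1c2oc(CCc3ccccc3)cc(=O)c2C=C[C@@H]1O | intermediate
6 | (7S,8S)-7,8-(isopropylidenedioxy)-2-(2-phenylethyl)-7,8-dihydro-4H-chromen-4-one | CC1(C)O[C@@H]2c3oc(CCc4ccccc4)cc(=O)c3C=C[C@@H]2O1 | intermediate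
7 | (5R,6R,7S,8S)-5,6-epoxy-7,8-(isopropylidenedioxy)-2-(2-phenylethyl)-5,6,7,8-tetrahydro-4H-chromen-4-one | CC1(C)O[C@@H]2c3oc(CCc4ccccc4)cc(=O)c3[C@H]5O[C@H]5[C@@H]2O1 | intermediate
8 | (5S,6R,7S,8S)-5,6-dihydroxy-7,8-(isopropylidenedioxy)-2-(2-phenylethyl)-5,6,7,8-tetrahydro-4H-chromen-4-one | CC1(C)O[C@@H]2c3oc(CCc4ccccc4)cc(=O)c3[C@H](O)[C@@H](O)[C@@H]2O1 | intermediate
9 | (5S,6S,7R,8S)-5,6-bis[(tert-butyldimethylsilyl)oxy]-7,8-(isopropylidenedioxy)-2-(2-phenylethyl)-5,6,7,8-tetrahydro-4H-chromen-4-one | CC1(C)O[C@@H]2c3oc(CCc4ccccc4)cc(=O)c3[C@H](O[Si](C)(C)C(C)(C)C)[C@@H](O[Si](C)(C)C(C)(C)C)[C@@H]2O1 | intermediate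
10 | (5S,6S,7R,8S)-5,6-bis[(tert-butyldimethylsilyl)oxy]-7,8-dihydroxy-2-(2-phenylethyl)-5,6,7,8-tetrahydro-4H-chromen-4-one | O[C@@H]1c2oc(CCc3ccccc3)cc(=O)c2[C@H](O[Si](C)(C)C(C)(C)C)[C@@H](O[Si](C)(C)C(C)(C)C)[C@@H]1O | intermediate
11 | 1-(5-bromo-2-hydroxy-4-methoxyphenyl)ethanone | CC(=O)c1cc(Br)c(OC)cc1O | starting material
12 | 1-(5-bromo-2-hydroxy-4-methoxyphenyl)-5-phenylpentane-1,3-dione | O=C(CC(=O)CCc1ccccc1)c1cc(Br)c(OC)cc1O | intermediate
13 | 6-bromo-7-methoxy-2-(2-phenylethyl)-4H-chromen-4-one | COc1cc2oc(CCc3ccccc3)cc(=O)c2cc1Br | intermediate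
14 | 6-iodo-7-methoxy-2-(2-phenylethyl)-4H-chromen-4-one | COc1cc2oc(CCc3ccccc3)cc(=O)c2cc1I | intermediate
15 | 6-{[(5S,6S,7R,8S)-5,6-bis[(tert-butyldimethylsilyl)oxy]-7-hydroxy-4-oxo-2-(2-phenylethyl)-5,6,7,8-tetrahydro-4H-chromen-8-yl]oxy}-7-methoxy-2-(2-phenylethyl)-4H-chromen-4-one | COc1cc2oc(CCc3ccccc3)cc(=O)c2cc1O[C@@H]1c2oc(CCc3ccccc3)cc(=O)c2[C@H](O[Si](C)(C)C(C)(C)C)[C@@H](O[Si](C)(C)C(C)(C)C)[C@@H]1O | intermediate
16 | 6-{[(5S,6R,7S,8S)-5,6,7-trihydroxy-4-oxo-2-(2-phenylethyl)-5,6,7,8-tetrahydro-4H-chromen-8-yl]oxy}-7-methoxy-2-(2-phenylethyl)-4H-chromen-4-one | COc1cc2oc(CCc3ccccc3)cc(=O)c2cc1O[C@@H]1c2oc(CCc3ccccc3)cc(=O)c2[C@H](O)[C@@H](O)[C@@H]1O | target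

## Step count and least certain steps

Total step count: 13. Longest linear sequence: 10 steps (steps 1 to 8, 12 and 13); steps 9 to 11 form the three-step branch to 14.

Step 3 (key step, new method).
- What may go wrong: the chromone may fail to bind productively, so that there is no turnover. Oxygen may be delivered to the wrong site (C5–C6, the phenyl ring, or a benzylic CH2 of the chain) or to the wrong face. The diol may also dehydrate to a phenol in the broth.
- Fallback, known chemistry only, from the ester 2 back to the route at the acetonide 6: ring C is built from a cyclohexenone and not from an arene.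
  - The known building block (R)-4-[(tert-butyldimethylsilyl)oxy]cyclohex-2-en-1-one F1 is deprotonated at C6 with LiN(iPr)2 (THF, −78 °C) and C-acetylated with 1-acetylbenzotriazole to the β-diketone (4R)-6-acetyl-4-[(tert-butyldimethylsilyl)oxy]cyclohex-2-en-1-one F2.
  - The dianion of F2 (LiN(iPr)2, 2.2 equiv) is acylated at the methyl group by 2 to the triketone (4R)-4-[(tert-butyldimethylsilyl)oxy]-6-(3-oxo-5-phenylpentanoyl)cyclohex-2-en-1-one F3.
  - Neutral cyclodehydration (PPh3, CCl4) closes ring D to (6R)-6-[(tert-butyldimethylsilyl)oxy]-2-(2-phenylethyl)-5,6-dihydro-4H-chromen-4-one F4, in which the enone double bond has become C7=C8.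
  - OsO4 (cat.) with N-methylmorpholine N-oxide adds to C7=C8 anti to the allylic silyloxy group, as is usual for cyclic allylic ethers, and should give (6R,7R,8S)-6-[(tert-butyldimethylsilyl)oxy]-7,8-dihydroxy-2-(2-phenylethyl)-5,6,7,8-tetrahydro-4H-chromen-4-one F5.
  - 2,2-Dimethoxypropane with PPTS gives the 7,8-O-isopropylidene acetal of F5 F6, and Bu4NF removes the silyl group to give (6R,7S,8S)-6-hydroxy-7,8-(isopropylidenedioxy)-2-(2-phenylethyl)-5,6,7,8-tetrahydro-4H-chromen-4-one F7.
  - Mesylation (MsCl, Et3N) gives the 6-O-methanesulfonate of F7 F8, and DBU in warm toluene eliminates it. Only a C5 hydrogen can stand anti to the leaving group, because H7 is syn to it, so the E2 reaction should form C5=C6 and give 6.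
  - The C6 stereocentre directs the dihydroxylation and is then erased.

Step 12.
- What may go wrong: arylation at O7 or at both hydroxyls, migration of the C6 silyl group to O7 under carbonate, slow coupling of the hindered alkoxide with reduction of 14 taking over, or base-induced elimination through deprotonation at C8.
- Fallback, from 10 back to the route at 16: the two hydroxyls are told apart by protecting groups before the coupling.
  - The less hindered O8 is silylated first (Et3SiCl, imidazole, CH2Cl2, −40 °C) to the 8-O-triethylsilyl ether of 10 F9.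
  - O7 is then capped (TBSOTf, 2,6-lutidine) to the 7-O-(tert-butyldimethylsilyl)-8-O-triethylsilyl derivative of 10 F10.
  - The triethylsilyl group alone is removed (PPTS, MeOH, 0 °C) to the 5,6,7-tris-O-(tert-butyldimethylsilyl) 8-alcohol F11.
  - F11 has one free hydroxyl and is coupled with 14 under the conditions of step 12 to the 5,6,7-tris-O-(tert-butyldimethylsilyl) ether of 16 F12 (the same compound as A1); HF·pyridine then gives 16.
  - A wrong regioisomer of the first silylation can be desilylated and recycled, which is not possible after an arylation.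

Step 6.
- What may go wrong: the acid needed to open the deactivated epoxide may also hydrolyse the dioxolane, or the opening may run through a free C5 cation and give some attack from the β face.
- Fallback, from 7 back to the route at 8: the epoxide is opened under conditions that are allowed to remove the acetal as well (0.5 M H2SO4, THF/H2O, rt), giving the tetrol (5S,6R,7S,8S)-5,6,7,8-tetrahydroxy-2-(2-phenylethyl)-5,6,7,8-tetrahydro-4H-chromen-4-one F13. 2,2-Dimethoxypropane with PPTS in acetone then re-forms the acetal on the only cis-diol, O7/O8, because a trans-fused dioxolane on the 5,6- or 6,7-diol is strained, and this gives 8.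

Step 8.
- What may go wrong: loss of a silyl ether (most likely at O6), or ionisation at C5 with epimerisation or elimination, before the dioxolane is hydrolysed.
- Fallback, from 8 back to the route at 16: O5 and O6 are bridged by one disiloxane group, which cannot migrate to O7 and resists acid better than two separate silyl ethers.
  - 1,3-Dichloro-1,1,3,3-tetraisopropyldisiloxane with imidazole in DMF converts 8 into the 5,6-O-(1,1,3,3-tetraisopropyldisiloxane-1,3-diyl) derivative of 8 F14.
  - Aqueous trifluoroacetic acid at 0 °C removes the acetal to the corresponding 7,8-diol F15.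
  - Coupling with 14 as in step 12 gives the bridged aryl ether F16, and Bu4NF buffered with AcOH releases 16.

## Further compounds

F1 | step 3 | (R)-4-[(tert-butyldimethylsilyl)oxy]cyclohex-2-en-1-one | O=C1C=C[C@H](O[Si](C)(C)C(C)(C)C)CC1
F2 | step 3 | (4R)-6-acetyl-4-[(tert-butyldimethylsilyl)oxy]cyclohex-2-en-1-one (C6 not defined, enolised) | CC(=O)C1C[C@@H](O[Si](C)(C)C(C)(C)C)C=CC1=O
F3 | step 3 | (4R)-4-[(tert-butyldimethylsilyl)oxy]-6-(3-oxo-5-phenylpentanoyl)cyclohex-2-en-1-one (C6 not defined, enolised) | O=C(CCc1ccccc1)CC(=O)C1C[C@@H](O[Si](C)(C)C(C)(C)C)C=CC1=O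
F4 | step 3 | (6R)-6-[(tert-butyldimethylsilyl)oxy]-2-(2-phenylethyl)-5,6-dihydro-4H-chromen-4-one | O=c1cc(CCc2ccccc2)oc2c1C[C@@H](O[Si](C)(C)C(C)(C)C)C=C2
F5 | step 3 | (6R,7R,8S)-6-[(tert-butyldimethylsilyl)oxy]-7,8-dihydroxy-2-(2-phenylethyl)-5,6,7,8-tetrahydro-4H-chromen-4-one | O=c1cc(CCc2ccccc2)oc2c1C[C@@H](O[Si](C)(C)C(C)(C)C)[C@H](O)[C@@H]2O
F6 | step 3 | 7,8-O-isopropylidene acetal of F5 | CC1(C)O[C@@H]2c3oc(CCc4ccccc4)cc(=O)c3C[C@@H](O[Si](C)(C)C(C)(C)C)[C@@H]2O1
F7 | step 3 | (6R,7S,8S)-6-hydroxy-7,8-(isopropylidenedioxy)-2-(2-phenylethyl)-5,6,7,8-tetrahydro-4H-chromen-4-one | CC1(C)O[C@@H]2c3oc(CCc4ccccc4)cc(=O)c3C[C@@H](O)[C@@H]2O1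
F8 | step 3 | 6-O-methanesulfonate of F7 | CC1(C)O[C@@H]2c3oc(CCc4ccccc4)cc(=O)c3C[C@@H](OS(C)(=O)=O)[C@@H]2O1
F9 | step 12 | 8-O-triethylsilyl ether of 10 | CC[Si](CC)(CC)O[C@@H]1c2oc(CCc3ccccc3)cc(=O)c2[C@H](O[Si](C)(C)C(C)(C)C)[C@@H](O[Si](C)(C)C(C)(C)C)[C@@H]1O
F10 | step 12 | 7-O-(tert-butyldimethylsilyl)-8-O-triethylsilyl derivative of 10 | CC[Si](CC)(CC)O[C@@H]1c2oc(CCc3ccccc3)cc(=O)c2[C@H](O[Si](C)(C)C(C)(C)C)[C@@H](O[Si](C)(C)C(C)(C)C)[C@@H]1O[Si](C)(C)C(C)(C)C
F11 | step 12 | 7-O-(tert-butyldimethylsilyl) derivative of 10 (5,6,7-tris-silyl ether, free 8-hydroxyl) | O[C@@H]1c2oc(CCc3ccccc3)cc(=O)c2[C@H](O[Si](C)(C)C(C)(C)C)[C@@H](O[Si](C)(C)C(C)(C)C)[C@@H]1O[Si](C)(C)C(C)(C)C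
F12 | step 12 | 5,6,7-tris-O-(tert-butyldimethylsilyl) ether of 16 | COc1cc2oc(CCc3ccccc3)cc(=O)c2cc1O[C@@H]1c2oc(CCc3ccccc3)cc(=O)c2[C@H](O[Si](C)(C)C(C)(C)C)[C@@H](O[Si](C)(C)C(C)(C)C)[C@@H]1O[Si](C)(C)C(C)(C)C
F13 | step 6 | (5S,6R,7S,8S)-5,6,7,8-tetrahydroxy-2-(2-phenylethyl)-5,6,7,8-tetrahydro-4H-chromen-4-one | O[C@@H]1c2oc(CCc3ccccc3)cc(=O)c2[C@H](O)[C@@H](O)[C@@H]1O
F14 | step 8 | 5,6-O-(1,1,3,3-tetraisopropyldisiloxane-1,3-diyl) derivative of 8 | CC1(C)O[C@@H]2c3oc(CCc4ccccc4)cc(=O)c3[C@@H]5O[Si](C(C)C)(C(C)C)O[Si](C(C)C)(C(C)C)O[C@H]5[C@@H]2O1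
F15 | step 8 | 7,8-diol from F14 (5,6-O-disiloxanediyl bridge kept) | O[C@@H]1c2oc(CCc3ccccc3)cc(=O)c2[C@@H]5O[Si](C(C)C)(C(C)C)O[Si](C(C)C)(C(C)C)O[C@H]5[C@@H]1O
F16 | step 8 | 5,6-O-(1,1,3,3-tetraisopropyldisiloxane-1,3-diyl) derivative of 16 | COc1cc2oc(CCc3ccccc3)cc(=O)c2cc1O[C@@H]1c2oc(CCc3ccccc3)cc(=O)c2[C@@H]5O[Si](C(C)C)(C(C)C)O[Si](C(C)C)(C(C)C)O[C@H]5[C@@H]1O
A1 | alternative 1 | 5,6,7-tris-O-(tert-butyldimethylsilyl) ether of 16 | COc1cc2oc(CCc3ccccc3)cc(=O)c2cc1O[C@@H]1c2oc(CCc3ccccc3)cc(=O)c2[C@H](O[Si](C)(C)C(C)(C)C)[C@@H](O[Si](C)(C)C(C)(C)C)[C@@H]1O[Si](C)(C)C(C)(C)C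
A2 | alternative 2 | 2-{[5,6,7-tris(tert-butyldimethylsilyloxy)-4-oxo-2-(2-phenylethyl)-5,6,7,8-tetrahydrochromen-8-yl]oxy}-5-(triisopropylsilyloxy)phenol, ring C configured as in 16 | Oc1cc(O[Si](C(C)C)(C(C)C)C(C)C)ccc1O[C@@H]1c2oc(CCc3ccccc3)cc(=O)c2[C@H](O[Si](C)(C)C(C)(C)C)[C@@H](O[Si](C)(C)C(C)(C)C)[C@@H]1O[Si](C)(C)C(C)(C)C
A3 | alternative 2 | (triisopropylsilyloxy)ethyne | C#CO[Si](C(C)C)(C(C)C)C(C)C
A4 | alternative 3 | 5-deoxy-6,7-bis-O-(tert-butyldimethylsilyl) derivative of 16 | COc1cc2oc(CCc3ccccc3)cc(=O)c2cc1O[C@@H]1c2oc(CCc3ccccc3)cc(=O)c2C[C@@H](O[Si](C)(C)C(C)(C)C)[C@@H]1O[Si](C)(C)C(C)(C)C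
A5 | alternative 3 | shikimic acid, (3R,4S,5R)-3,4,5-trihydroxycyclohex-1-ene-1-carboxylic acid | C1[C@H]([C@@H]([C@@H](C=C1C(=O)O)O)O)O
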